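At early times the readings follow the starting material, so the fraction of it left comes first.

in all of them: starting material 20 mM
- north: partner 0.38 equiv; run made earlier
- east: partner 1.4 equiv; run made earlier
- delta: partner 0.260 equiv; time 25 h
- zeta: partner 1.05 equiv; time 25 h

| run | time / h | target / % | starting material / % |
|---|---|---|---|
| north | 1.33 | 0 | 65 |
| north | 2.50 | 2 | 42 |
| north | 5.00 | 2 | 18 |
| north | 10.0 | 5 | 1 |
| north | 20.0 | 11 | 0 |
| east | 4.00 | 8 | 28 |
| east | 8.00 | 16 | 9 |
| east | 10.0 | 20 | 3 |
| east | 15.0 | 27 | 2 |
| east | 20.0 | 34 | 1 |

(scatter of a reading: 2 percentage points)

1. the winner by amount of target, in percent of the starting material charged; "neither" if no more than 2 percentage points parts them (delta / zeta / neither)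
2. how much target is there at the end, in percent of the starting material charged: delta
3. how much target is there at the end, in percent of the starting material charged: zeta

- amounts and yields of target count crystals too
- given per volume of solution although it is solid: crystals
- the numbers in the tables scatter by 2 percentage points (one standard deviation)
- reactions considered so far: crystals <-> target; partner -> second intermediate; target <-> isomer of the product; 2 second intermediate -> homo product; partner -> decomposed reagent; open intermediate + second intermediate -> target; starting material -> open intermediate

Consider what each number could move. The decay constant of the starting material moves little of what is left of it at the end. The north run reads 18% at 5.00 h, and if each further span of that length multiplies by the same fraction, the reckoning leaves 0.0189% at 25 h. A reading twice as high still leaves 0.605%. The amount of partner matters: from north to east it rises 3.68-fold and target at 20.0 h rises 3.09-fold. The share of partner that reaches target matters too, and it carries the scatter, 2 percentage points against the 11% of north.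

That share is the number to carry. North gives 0.289 per equivalent at 20.0 h. Target in the north readings climbs roughly in a straight line, so stretching to 25 h gives 0.362, the partner yield: the part of the charged partner found as target. East, stretched the same way, gives 0.304. In delta partner is the limiting reagent at 0.260 equiv, and north's yield gives 9.41%. East's yield gives zeta 31.9%. The forecast names zeta the winner, with 9% for delta and 31% for zeta, each a little lower than this reckoning, holding that “about 30–34% of the partner charged should end up as target”.

zeta wins, with 8.53% in delta and 28.8% in zeta at 25 h.

    crystals ⇌ target, rate k1*(cs1 - [target]) while solid is left; crystals form when [target] > cs1 (solubility = 0.360 mM, k = 16.1 h⁻¹)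
    partner → second intermediate (k = 0.931 h⁻¹)
    target ⇌ isomer of the product (K = 1.95, k = 0.338 h⁻¹)
    2 second intermediate → homo product (k = 2.28 M⁻¹ h⁻¹)
    partner → decomposed reagent (k = 0.207 h⁻¹)
    open intermediate + second intermediate → target (k = 2.58 M⁻¹ h⁻¹)
    starting material → open intermediate (k = 0.344 h⁻¹)

Starting from north, moving partner alone to the zeta amount brings 25.6%, and moving time alone brings 12.8%. The partner yield now reads 0.328 in delta and 0.274 in zeta, against the 0.362 and 0.304 carried. For the neighbour flask with 0.160 equiv of partner, the carried 0.362 reckons 5.79%; the computed flask gives 4.47%.

The data were generated by integration with constants of no real substance.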